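The earlier runs and the new flask were computed from invented constants; the scatter is artificial.

The chemist taking over this bench finds a stirred, closed flask of substrate; this note says what it will hold when they come.

| setting | delta | zeta | flask |
|---|---|---|---|
| substrate | 1 M | 2.2 M | 1.5 M |
| remark | run made earlier | run made earlier |  |
| time |  |  | 15 min |

| run | time / min | target / % | crystals / % | substrate / % |
|---|---|---|---|---|
| delta | 1.33 | 8.5 | 3.0 | 87.7 |
| delta | 2.50 | 15.6 | 8.7 | 79.8 |
| delta | 4.00 | 16.4 | 13.7 | 70.7 |
| delta | 5.00 | 20.8 | 15.1 | 67.2 |
| delta | 6.00 | 20.2 | 15.5 | 66.4 |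
| delta | 8.00 | 21.3 | 17.5 | 59.6 |
| delta | 10.0 | 20.8 | 16.9 | 53.5 |
| zeta | 1.33 | 19.9 | 18.6 | 75.5 |
| zeta | 2.50 | 32.8 | 29.8 | 62.6 |
| zeta | 4.00 | 42.0 | 38.4 | 52.3 |
| zeta | 5.00 | 46.5 | 43.8 | 45.2 |
| zeta | 6.00 | 46.6 | 46.5 | 41.1 |
| zeta | 8.00 | 51.6 | 49.3 | 32.8 |
| zeta | 10.0 | 53.6 | 52.1 | 30.1 |

(standard deviation of a reading: 1 percentage point)

- percent here means substrate units held: one target or crystals or over-reaction product counts as two
- what is said of target includes crystals
- crystals is a solid; its amount is given per volume of the solution
- what may be going on: 2 substrate <-> target; crystals <-> target; target -> over-reaction product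

* amount of target and crystals together at 15 min, in percent of the substrate charged
* concentration of target in solution at 15 min, in percent of saturation

1. Substrate gives target, target falls out as crystals, and over-reaction product is what the balance of substrate and target misses.

2. At 10.0 min, target minus crystals reads 0.0390 M in delta and 0.0330 M in zeta, in substrate units. So we take [target] in solution as nearly constant while crystals stand.

3. Over-reaction product should then grow steadily, a zero-order loss. It averages 0.0257 M min⁻¹ in delta and 0.0359 M min⁻¹ in zeta, though zeta was charged twice as much. Their mean, 0.0308 M min⁻¹, is the drain, the over-reaction product formed per minute in substrate units.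

4. By our reckoning, the drain takes 30.8 % of this flask's charge by 15 min; substrate and target share the rest.

5. Don't extend the time: delta's target reads 20.8 % at 5.00 min and 20.8 % at 10.0 min, while its substrate falls from 67.2 % to 53.5 %.

6. The forecast gives 37 % of target and crystals together, with the solution at 98 % of saturation, holding that “over-reaction runs at a roughly constant rate”.

The flask gives 38.6 % of target and crystals together, with the solution at 96.5 % of saturation.

    2 substrate ⇌ target (K = 0.140 M⁻¹, k = 0.00111 M⁻¹ s⁻¹)
    crystals ⇌ target, rate k2*(cs2 - [target]) while solid is left; crystals form when [target] > cs2 (solubility = 23.0 mM, k = 0.0860 s⁻¹)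
    target → over-reaction product (k = 0.00859 s⁻¹)

At 15.0 min this flask holds 27.1 % as over-reaction product against the drain's 30.8 %, with crystals at 35.6 %, and dissolved target is made and used at a ratio of 0.986. The neighbouring flask is charged with 2.5 M of substrate, more than this flask, and read at the same time; carrying the same drain over as an assumption, we reckon 18.5 % of its charge as over-reaction product. That flask holds 58.1 % as target and crystals together, 22 % as substrate, and 19.8 % as over-reaction product.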